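The decalin is cut at C1–C2 and C9–C10. One Lewis-acid operation on a ring-free aldehyde makes both bonds. The isopropenyl CH2 (C1) attacks the C2 aldehyde and closes ring A. The C10 cation is then captured by the C8=C9 allylsilane, which closes ring B last and leaves the C8=C17 methylene. The step exploits the 1,3-relation of the C2 carbinol to quaternary C10 and the exocyclic alkene flanking C9. C2, C10 and C9 are relayed from C4/C5, which derive from the single stereocentre of (S)-carvone; its ring is alkylated twice and then cleaved. Allylic hydroxylation finally installs 7α-OH.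

Key step: step 11

Remark: labdane numbering is used for every intermediate. Ring A is C1–C5 and C10, and ring B is C5–C10. The side chain is C11, C12, C13(=O), C16. C17 is the exocyclic CH2, C18 (α-CH3) and C19 (β-CH2OAc) sit on C4, and C20 sits on C10. Centres that are erased later (C4 in 3, C8 in 6, the epoxide CH in 16) are drawn as the expected major epimer or left open.

Step 1
Reactants: 1 (S)-(+)-carvone; 2 prenyl bromide
Product: 3 (5S,6R)-6-prenylcarvone
Conditions: LDA, THF, −78 °C; then 2, −78 → 0 °C
Reagents that add atoms: none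
Why: Kinetic α′-deprotonation of the enone and SN2 enolate alkylation with an allylic bromide is standard for carvone; the new C4 centre should form mainly trans to the C5 isopropenyl group but is erased again in step 2.

Step 2
Reactants: 3 (5S,6R)-6-prenylcarvone
Product: 4 (5R,6S)-6-methyl-6-prenylcarvone
Conditions: LDA, THF–DMPU, −78 °C; MeI, −78 → −20 °C
Reagents that add atoms: iodomethane, CI
Why: Enolate alkylation of the fully substituted cross-conjugated enolate: the C5 isopropenyl group, pushed pseudo-axial by A(1,2) strain, shields one face, so MeI should enter anti to it and set quaternary C4 with C18 trans and the prenyl arm (C3–C2) cis to C10.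

Step 3
Reactants: 4 (5R,6S)-6-methyl-6-prenylcarvone
Product: 6 (5R,6S)-2-hydroxy-2,6-dimethyl-6-prenyl-5-isopropenylcyclohexanone (C8 epimers), via lithium enolate 5 (not isolated)
Conditions: L-Selectride (1.05 equiv), THF, −78 °C; then Davis oxaziridine, −78 → −40 °C; H2O
Reagents that add atoms: L-Selectride, [Li+].CCC(C)[BH-](C(C)CC)C(C)CC (Li in 5 only); 2-(phenylsulfonyl)-3-phenyloxaziridine, O=S(=O)(N1OC1c1ccccc1)c1ccccc1
Why: Conjugate reduction–enolate trapping: L-Selectride adds hydride 1,4 to the hindered enone (at C7), which gives the C19=C8 enolate regiospecifically, and Davis oxidation hydroxylates it at C8, whose configuration is irrelevant because step 4 turns it into a ketone.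

Step 4
Reactants: 6 α-ketol
Product: 7 methyl (2S,3R)-2-methyl-2-prenyl-3-isopropenyl-6-oxoheptanoate
Conditions: Pb(OAc)4, MeOH–PhH, 0 °C → rt
Reagents that add atoms: methanol, CO
Why: Criegee-type oxidative cleavage of an α-ketol through its methanol hemiketal breaks only the C19–C8 bond, so the temporary ring opens to the C19 methyl ester and the C8 methyl ketone while C4 and C5 are untouched.

Step 5
Reactants: 7 keto ester
Product: 9 methyl (2S,3R)-2-methyl-2-prenyl-3-isopropenylhept-6-ynoate, via enol phosphate 8 (not isolated)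
Conditions: LDA (1.1 equiv), THF, −78 °C; ClP(O)(OEt)2; LDA (2.3 equiv), −78 °C → rt; H2O
Reagents that add atoms: diethyl chlorophosphate, CCOP(=O)(Cl)OCC (in 8 only)
Why: Methyl ketone to terminal alkyne by kinetic enolisation at CH3 (C9), O-phosphorylation and base-induced elimination of the enol phosphate; the ester has no α-hydrogen and is neopentyl, so it should survive LDA.

Step 6
Reactants: 9 alkynyl ester
Product: 10 (2S,3R)-2-methyl-2-prenyl-3-isopropenylhept-6-yn-1-ol
Conditions: LiAlH4, Et2O, 0 °C → rt
Reagents that add atoms: none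
Why: Hydride reduction of the ester gives the neopentyl C19 alcohol, and the alkyne and the two unactivated alkenes are inert to LiAlH4.

Step 7
Reactants: 10 alkynol
Product: 11 (2S,3R)-2-methyl-2-prenyl-3-isopropenylhept-6-yn-1-yl acetate
Conditions: Ac2O, pyridine, DMAP (cat.), CH2Cl2, rt
Reagents that add atoms: acetic anhydride, CC(=O)OC(C)=O
Why: DMAP-catalysed acylation puts the C19 acetate of the target in place before any other hydroxyl group exists, so no later differentiation of alcohols is needed.

Step 8
Reactants: 11 alkynyl acetate; 12 methyl vinyl ketone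
Product: 15 (2S,3R,6Z)-6-bromo-2-methyl-10-oxo-2-prenyl-3-isopropenylundec-6-en-1-yl acetate, via bromoalkenyl-9-BBN 13 (not isolated), via boron enolate 14 (not isolated)
Conditions: B-Br-9-BBN, CH2Cl2, 0 °C; then 12, 0 °C → rt; H2O
Reagents that add atoms: B-bromo-9-borabicyclo[3.3.1]nonane, BrB1C2CCCC1CCC2
Why: syn-Bromoboration is specific for the terminal alkyne (Br to C8, B to C9) and the alkenyl-9-BBN then adds 1,4 to s-cis methyl vinyl ketone through a cyclic transition state with retention, so C11–C16 is attached and the alkene geometry (C7 trans to C11) is fixed.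

Step 9
Reactants: 15 bromo ketone
Product: 17 (2S,3R,6Z)-6-bromo-2-methyl-10-oxo-2-(2-oxoethyl)-3-isopropenylundec-6-en-1-yl acetate, via prenyl epoxide 16 (not isolated)
Conditions: mCPBA (1.0 equiv), CH2Cl2, 0 °C; then H5IO6, THF–H2O, 0 °C
Reagents that add atoms: 3-chloroperbenzoic acid, O=C(OO)c1cccc(Cl)c1
Why: Prilezhaev epoxidation picks the electron-rich trisubstituted prenyl alkene over the hindered 1,1-disubstituted and the bromine-deactivated alkenes, and periodic acid cleaves the epoxide via the diol to the C2 aldehyde and acetone.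

Step 10
Reactants: 17 bromo keto aldehyde
Product: 18 (2S,3R,6Z)-2-methyl-10-oxo-2-(2-oxoethyl)-3-isopropenyl-6-[(trimethylsilyl)methyl]undec-6-en-1-yl acetate
Conditions: Me3SiCH2Li, ZnCl2, THF, 0 °C; then 17, PdCl2(dppf) (5 mol %), THF, rt
Reagents that add atoms: (trimethylsilyl)methylzinc chloride, C[Si](C)(C)C[Zn]Cl
Why: Negishi coupling of an alkenyl bromide with a silylmethylzinc reagent proceeds with retention of geometry and gives the allylsilane, and the Me3SiCH2–Zn group, which adds poorly to carbonyl groups, should leave aldehyde, ketone and acetate alone.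

Step 11
Reactants: 18 allylsilane keto aldehyde
Product: 20 19-acetoxy-2α-hydroxy-14,15-dinorlabd-8(17)-en-13-one, via ring-A C10 cation 19 (not isolated)
Conditions: MeAlCl2 (4 equiv), CH2Cl2 (5 mM), −78 → −40 °C; aqueous work-up
Reagents that add atoms: none
Why: MeAlCl2 binds the C2 aldehyde, the isopropenyl CH2 (C1) attacks it to close ring A and place a tertiary cation at C10 (19), the C8=C9 allylsilane attacks C10 through C9 to close ring B, and loss of the silyl group from C17 gives the C8=C17 methylene. The closest known reaction type is the Prins-initiated cation–olefin polycyclisation with allylsilane termination. Ring A closes 6-endo-trig (C1–C2) and ring B 6-endo-trig (C9–C10), both through chairs with anti addition across C1=C10 (C2–C1 and C10–C9 antiperiplanar). C10 and the trans ring fusion follow from the equatorial C5 side chain fixed by the carvone-derived C4/C5 pair, C9 follows from the alkene geometry (C11 trans to C7 becomes equatorial), and C2 carries its aluminium-bound oxygen equatorial (2α) because the axial site is 1,3-diaxial to C19 and C20. The step needs aldehyde over ketone selectivity, six-membered Prins closure over direct eight-membered attack of the silane on C2, and cation capture over proton loss. These are secured by the higher electrophilicity of the aldehyde and the gem-dialkyl effect of C4, by ring size and high dilution, and by the β-silyl effect together with MeAlCl2 acting as proton scavenger.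

Step 12
Reactants: 20 bicyclic hydroxy ketone
Product: 21 19-acetoxy-2α,7α-dihydroxy-14,15-dinorlabd-8(17)-en-13-one (target)
Conditions: SeO2 (0.3 equiv), t-BuOOH (2 equiv), CH2Cl2, 0 °C → rt
Reagents that add atoms: selenium dioxide, O=[Se]=O (oxygen carrier); tert-butyl hydroperoxide, CC(C)(C)OO (terminal oxidant)
Why: SeO2/TBHP allylic hydroxylation (ene reaction then [2,3]-sigmatropic shift): selenium binds C17 while the axial 7α-H is removed and oxygen returns to the same α face, CH2 (C7) being preferred over the hindered methine C9, so the axial 7α-alcohol should result.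

Compound list
1 | (S)-(+)-carvone | CC1=CC[C@@H](CC1=O)C(C)=C | starting material
2 | prenyl bromide (1-bromo-3-methylbut-2-ene) | CC(C)=CCBr | starting material
3 | (5S,6R)-6-prenylcarvone (prenyl trans to isopropenyl) | CC1=CC[C@H](C(C)=C)[C@@H](CC=C(C)C)C1=O | intermediate
4 | (5R,6S)-6-methyl-6-prenylcarvone (methyl trans, prenyl cis to isopropenyl) | CC1=CC[C@H](C(C)=C)[C@](C)(CC=C(C)C)C1=O | intermediate
5 | lithium enolate from 1,4-reduction of 4 | [Li]OC1=C(C)CC[C@H](C(C)=C)[C@]1(C)CC=C(C)C | intermediate
6 | (5R,6S)-2-hydroxy-2,6-dimethyl-6-prenyl-5-isopropenylcyclohexanone, epimers at the carbinol carbon | CC1(O)CC[C@H](C(C)=C)[C@](C)(CC=C(C)C)C1=O | intermediate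
7 | methyl (2S,3R)-2-methyl-2-prenyl-3-isopropenyl-6-oxoheptanoate | COC(=O)[C@@](C)(CC=C(C)C)[C@H](CCC(C)=O)C(C)=C | intermediate
8 | terminal diethyl enol phosphate of 7 | COC(=O)[C@@](C)(CC=C(C)C)[C@H](CCC(=C)OP(=O)(OCC)OCC)C(C)=C | intermediate
9 | methyl (2S,3R)-2-methyl-2-prenyl-3-isopropenylhept-6-ynoate | COC(=O)[C@@](C)(CC=C(C)C)[C@H](CCC#C)C(C)=C | intermediate
10 | (2S,3R)-2-methyl-2-prenyl-3-isopropenylhept-6-yn-1-ol | OC[C@@](C)(CC=C(C)C)[C@H](CCC#C)C(C)=C | intermediate
11 | (2S,3R)-2-methyl-2-prenyl-3-isopropenylhept-6-yn-1-yl acetate | CC(=O)OC[C@@](C)(CC=C(C)C)[C@H](CCC#C)C(C)=C | intermediate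
12 | methyl vinyl ketone | C=CC(C)=O | starting material
13 | (Z)-2-bromoalkenyl-9-BBN from 11 | CC(=O)OC[C@@](C)(CC=C(C)C)[C@H](CC/C(Br)=C/B1C2CCCC1CCC2)C(C)=C | intermediate
14 | 9-BBN enolate of 15 | CC(=O)OC[C@@](C)(CC=C(C)C)[C@H](CC/C(Br)=C/CC=C(C)OB1C2CCCC1CCC2)C(C)=C | intermediate
15 | (2S,3R,6Z)-6-bromo-2-methyl-10-oxo-2-prenyl-3-isopropenylundec-6-en-1-yl acetate | CC(=O)OC[C@@](C)(CC=C(C)C)[C@H](CC/C(Br)=C/CCC(C)=O)C(C)=C | intermediate
16 | prenyl epoxide of 15 (epimers at the epoxide CH) | CC(=O)OC[C@@](C)(CC1OC1(C)C)[C@H](CC/C(Br)=C/CCC(C)=O)C(C)=C | intermediate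
17 | (2S,3R,6Z)-6-bromo-2-methyl-10-oxo-2-(2-oxoethyl)-3-isopropenylundec-6-en-1-yl acetate | CC(=O)OC[C@@](C)(CC=O)[C@H](CC/C(Br)=C/CCC(C)=O)C(C)=C | intermediate
18 | (2S,3R,6Z)-2-methyl-10-oxo-2-(2-oxoethyl)-3-isopropenyl-6-[(trimethylsilyl)methyl]undec-6-en-1-yl acetate | CC(=O)OC[C@@](C)(CC=O)[C@H](CC/C(C[Si](C)(C)C)=C/CCC(C)=O)C(C)=C | intermediate
19 | ring-A tertiary C10 cation (drawn without the Lewis acid on O2) | C[C+]1C[C@@H](O)C[C@](C)(COC(C)=O)[C@@H]1CC/C(C[Si](C)(C)C)=C/CCC(C)=O | intermediate
20 | 19-acetoxy-2α-hydroxy-14,15-dinorlabd-8(17)-en-13-one (5α-H, 9α-H, 10β-CH3) | C=C1CC[C@H]2[C@@](C)(COC(C)=O)C[C@H](O)C[C@]2(C)[C@H]1CCC(C)=O | intermediate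
21 | 19-acetoxy-2α,7α-dihydroxy-14,15-dinorlabd-8(17)-en-13-one (2R,4S,5R,7R,9R,10S) | C=C1[C@H](O)C[C@H]2[C@@](C)(COC(C)=O)C[C@H](O)C[C@]2(C)[C@H]1CCC(C)=O | target

Total step count: 12. Longest linear sequence: 12 steps from (S)-carvone.

Steps most likely to fail

Step 11. The C10 cation may lose a proton (ene-type termination) before ring B closes. The allylsilane may be protodesilylated or may attack the aldehyde of a second molecule. Incomplete chair–chair organisation may also erode control of the ring fusion. The fallback sets out from 17 and comes back at 20. It separates the two ring closures and closes ring A before any silane is present. Treatment of 17 with MeAlCl2 at −78 °C should give, by Prins closure and chloride capture at C10, the ring-A chlorohydrin bromide F1. Negishi coupling as in step 10, now on a molecule without aldehyde or isopropenyl group, gives the ring-A chlorohydrin allylsilane F2. TiCl4 with 2,6-di-tert-butylpyridine at −78 °C re-ionises the tertiary chloride. The allylsilane then alkylates C10 (tertiary chloride–allylsilane coupling), which closes ring B and returns to 20.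

Step 10. Transfer of the silylmethyl group from zinc to palladium may be slow. The alkenylpalladium species could then insert into the nearby isopropenyl group (5-exo carbopalladation), or the zinc reagent could add to the free aldehyde. The fallback sets out from 17 and comes back at 18. Both carbonyl groups are masked with ethylene glycol and PPTS to give the bis-dioxolane bromide F3. The faster Kumada coupling with Me3SiCH2MgCl (Pd(PPh3)4 or Fe(acac)3, THF, 0 °C) gives the bis-dioxolane allylsilane F4. PPTS in wet acetone then releases aldehyde and ketone to give 18.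

Step 4. The ketone next to quaternary C4 may not form the hemiketal that the cleavage needs. The reaction would then stall and lead(IV) would begin to attack the alkenes. The fallback sets out from 6 and comes back at 7, and it replaces ketol cleavage by glycol cleavage. LiAlH4 reduces 6 to the 1,2-diol F5. NaIO4 in aqueous THF cleaves this to the keto aldehyde F6. Pinnick oxidation (NaClO2, NaH2PO4, 2-methyl-2-butene) oxidises only the aldehyde and gives the keto acid F7. Trimethylsilyldiazomethane in MeOH–PhH then gives 7.

Further compounds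
F1 | step 11 | ring-A chlorohydrin bromide (2α-OH, C10–Cl, configuration at C10 open) | CC1(Cl)C[C@@H](O)C[C@](C)(COC(C)=O)[C@@H]1CC/C(Br)=C/CCC(C)=O
F2 | step 11 | ring-A chlorohydrin allylsilane | CC1(Cl)C[C@@H](O)C[C@](C)(COC(C)=O)[C@@H]1CC/C(C[Si](C)(C)C)=C/CCC(C)=O
F3 | step 10 | bis-dioxolane bromide | CC(=O)OC[C@@](C)(CC1OCCO1)[C@H](CC/C(Br)=C/CCC1(C)OCCO1)C(C)=C
F4 | step 10 | bis-dioxolane allylsilane | CC(=O)OC[C@@](C)(CC1OCCO1)[C@H](CC/C(C[Si](C)(C)C)=C/CCC1(C)OCCO1)C(C)=C
F5 | step 4 | 1,2-diol from 6 (carbinol centres open) | CC1(O)CC[C@H](C(C)=C)[C@](C)(CC=C(C)C)C1O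
F6 | step 4 | (2S,3R)-2-methyl-2-prenyl-3-isopropenyl-6-oxoheptanal | O=C[C@@](C)(CC=C(C)C)[C@H](CCC(C)=O)C(C)=C
F7 | step 4 | (2S,3R)-2-methyl-2-prenyl-3-isopropenyl-6-oxoheptanoic acid | OC(=O)[C@@](C)(CC=C(C)C)[C@H](CCC(C)=O)C(C)=C
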